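**Plan**

- Retrosynthesis: the two C5–prenyl bonds are cut first, which returns the dearomatised C5 to the free CH of an aromatic acylphloroglucinol. Next the two methyl–carbinol bonds are cut (tertiary alcohol back to a C2 methyl ester), then C3–C2 and O1–C2 of the dihydrofuran together, and last C3–C3a (a Mannich carbon).
- Enabling feature (benzofuran numbering O1, C2, C3, C3a, C4–C7, C7a): C3 is a methylene on C3a, ortho to the C7a oxygen. The unit C3=C3a–C7a=O can therefore be unmasked as an ortho-quinone methide, and C2 can be delivered to it as a one-carbon sulfonium ylide.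
- Forward: phlorisobutyrophenone is MOM-protected at the C4 oxygen, aminomethylated and quaternised. A [4+1] annulation with a chiral thiolanium ylide then closes the dihydrofuran, the only ring that is built; the carbocycle is the original arene.
- The ester is converted into the carbinol with MeMgBr, the MOM group is removed, and double prenylation at C5 dearomatises the ring to the enolised triketone.
- Stereochemistry: the single stereocentre C2 (S) is set in the annulation by the trans-2,5-dimethylthiolanium group, made from enantiopure hexane-2,5-diol with double inversion. No later step touches C2.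

Key step: step 7

Assumption: whichever enantiomer of the thiolanium ylide delivers the (S)-configured C2 is taken; either hand of hexane-2,5-diol can be carried through the same steps.

**Route**

Step 1
Reactants: 1 hexane-2,5-diol (one enantiomer)
Product: 2 hexane-2,5-diyl dimethanesulfonate
Conditions: MsCl (2.4 equiv), Et3N (3 equiv), CH2Cl2, 0 °C
Reagents that add atoms: methanesulfonyl chloride CS(=O)(=O)Cl
Why: Mesylation takes place at oxygen only, so both carbinol carbons keep their configuration while becoming SN2-active.

Step 2
Reactants: 2 hexane-2,5-diyl dimethanesulfonate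
Product: 4 trans-2,5-dimethylthiolane, via thiolate mesylate 3 (not isolated)
Conditions: Na2S·9H2O (1.2 equiv), EtOH, rt → 50 °C
Reagents that add atoms: sodium sulfide (Na2S) [Na+].[Na+].[S-2]
Why: Two successive SN2 displacements by sulfur, the second a 5-exo-tet closure, invert both centres and should turn the chiral dimesylate into the trans-thiolane.

Step 3
Reactants: 4 trans-2,5-dimethylthiolane, 5 methyl bromoacetate
Product: 6 trans-1-(2-methoxy-2-oxoethyl)-2,5-dimethylthiolan-1-ium bromide
Conditions: acetone, rt, 48 h
Reagents that add atoms: none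
Why: S-Alkylation of the sulfide by the activated α-bromo ester gives the sulfonium salt, and because the two lone pairs of the twofold-symmetric thiolane are homotopic a single salt forms in which sulfur is not a stereocentre.

Step 4
Reactants: 7 phlorisobutyrophenone [1-(2,4,6-trihydroxyphenyl)-2-methylpropan-1-one]
Product: 8 1-[2,6-dihydroxy-4-(methoxymethoxy)phenyl]-2-methylpropan-1-one
Conditions: MOMCl (1.05 equiv), iPr2NEt (1.1 equiv), CH2Cl2, 0 °C
Reagents that add atoms: chloromethyl methyl ether COCCl
Why: O-Alkylation with one equivalent of MOMCl should fall on the hydroxyl para to the acyl group, which is the most acidic and the only one not hydrogen-bonded to the ketone.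

Step 5
Reactants: 8 1-[2,6-dihydroxy-4-(methoxymethoxy)phenyl]-2-methylpropan-1-one
Product: 9 1-{3-[(dimethylamino)methyl]-2,6-dihydroxy-4-(methoxymethoxy)phenyl}-2-methylpropan-1-one
Conditions: CH2O (37% aq, 1.0 equiv) premixed with Me2NH (40% aq, 1.2 equiv), EtOH, 0 °C → rt
Reagents that add atoms: formaldehyde C=O; dimethylamine CNC
Why: Mannich aminomethylation of the electron-rich phenol occurs at one of its two equivalent free ring positions (each ortho to a free hydroxyl), premixing with the amine keeps free formaldehyde low, and one equivalent limits the reaction to mono-substitution.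

Step 6
Reactants: 9 1-{3-[(dimethylamino)methyl]-2,6-dihydroxy-4-(methoxymethoxy)phenyl}-2-methylpropan-1-one
Product: 10 [2,4-dihydroxy-6-(methoxymethoxy)-3-(2-methylpropanoyl)phenyl]-N,N,N-trimethylmethanaminium iodide
Conditions: MeI (5 equiv), acetone, rt, dark
Reagents that add atoms: iodomethane CI
Why: Menshutkin quaternisation of the benzylic amine, far more nucleophilic than the chelated phenols when no base is present, gives a salt that is stable while protonated but expels trimethylamine at low temperature once the phenol is deprotonated.

Step 7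
Reactants: 10 [2,4-dihydroxy-6-(methoxymethoxy)-3-(2-methylpropanoyl)phenyl]-N,N,N-trimethylmethanaminium iodide, 6 trans-1-(2-methoxy-2-oxoethyl)-2,5-dimethylthiolan-1-ium bromide (the enantiomer that delivers the (S)-ester)
Product: 14 methyl (2S)-6-hydroxy-4-(methoxymethoxy)-7-(2-methylpropanoyl)-2,3-dihydro-1-benzofuran-2-carboxylate, via sulfonium ylide 11 (not isolated), via ortho-quinone methide 12 (not isolated), via phenoxide sulfonium betaine 13 (not isolated)
Conditions: 6 (2.0 equiv), Cs2CO3 (4 equiv), CH2Cl2, −20 °C; 10 in MeCN added over 4 h; −20 → 0 °C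
Reagents that add atoms: none
Why: Proposed new method: carbonate turns 6 into ylide 11 and deprotonates 10, whose phenoxide expels trimethylamine to give quinone methide 12; the ylide carbon adds to the exocyclic methylene (C3) with re-aromatisation to betaine 13, and the C7a phenoxide then displaces the thiolane from C2, so that C3–C2 and O1–C2 form in one flask. The closest known reaction type is the [4+1] annulation of in situ generated ortho-quinone methides with stabilised sulfonium or ammonium ylides, racemic for unsubstituted methides and asymmetric only where the methide carbon carries a substituent; new here is that the sulfonium group alone must induce asymmetry at C2. The dihydrofuran closes by a 5-exo-tet SN2 substitution with inversion at C2. The C2 stereocentre is controlled by the twofold-symmetric thiolanium group: the betaine epimers interconvert through deprotonation of the acidic C2–H (alpha to ester and sulfonium) and through reversal of the addition, and the epimer whose departing sulfide clashes least with the backside-attacking aryloxide should close faster (Curtin–Hammett selection), the (R)-betaine giving the (S)-ester. The step needs closure onto the oxygen next to the acyl group and must outrun self-condensation of the methide; the MOM ether blocks the C4 oxygen, the C6 hydroxyl is para to the methylene and cannot reach C2, and slow addition of 10 to an excess of preformed ylide keeps the methide concentration low.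

Step 8
Reactants: 14 methyl (2S)-6-hydroxy-4-(methoxymethoxy)-7-(2-methylpropanoyl)-2,3-dihydro-1-benzofuran-2-carboxylate
Product: 16 1-[(2S)-6-hydroxy-2-(2-hydroxypropan-2-yl)-4-(methoxymethoxy)-2,3-dihydro-1-benzofuran-7-yl]-2-methylpropan-1-one, via methyl ketone 15 (not isolated)
Conditions: MeMgBr (4.5 equiv), THF, −40 → 0 °C; aqueous work-up
Reagents that add atoms: methylmagnesium bromide (MeMgBr) C[Mg]Br
Why: Double Grignard addition to the methyl ester gives the tertiary carbinol, while the aryl ketone (two ortho oxygens, an isopropyl group, and held as a magnesium-chelated phenoxide, i.e. a vinylogous carboxylate) should resist attack, and C2 should keep its configuration because addition to the α-aryloxy ester outpaces enolisation at low temperature.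

Step 9
Reactants: 16 1-[(2S)-6-hydroxy-2-(2-hydroxypropan-2-yl)-4-(methoxymethoxy)-2,3-dihydro-1-benzofuran-7-yl]-2-methylpropan-1-one
Product: 17 1-[(2S)-4,6-dihydroxy-2-(2-hydroxypropan-2-yl)-2,3-dihydro-1-benzofuran-7-yl]-2-methylpropan-1-one
Conditions: HCl (1.25 M in MeOH), 40 °C
Reagents that add atoms: none
Why: Acid-catalysed acetal exchange removes the aryl MOM ether, methanol trapping the formaldehyde unit as dimethoxymethane, while the tertiary alcohol (deactivated towards ionisation by the adjacent ring oxygen) and C2 are left alone.

Step 10
Reactants: 17 1-[(2S)-4,6-dihydroxy-2-(2-hydroxypropan-2-yl)-2,3-dihydro-1-benzofuran-7-yl]-2-methylpropan-1-one, 18 prenyl bromide (1-bromo-3-methylbut-2-ene)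
Product: 20 garcinielliptone HD [(2S,7Z)-7-(1-hydroxy-2-methylpropylidene)-2-(2-hydroxypropan-2-yl)-5,5-bis(3-methylbut-2-en-1-yl)-2,3-dihydro-1-benzofuran-4,6(5H,7H)-dione], via 5-prenyl phenol 19 (not isolated)
Conditions: 18 (2.2 equiv), 10% aq KOH, 0 °C; acidic work-up
Reagents that add atoms: none
Why: Alkylative dearomatisation of an acylphloroglucinol: the dianion is C-prenylated at C5, the only unsubstituted ring carbon and the one flanked by both oxyanions, and phenol 19 is alkylated again at the same carbon because only that attack leads to the conjugated enolised triketone, water as solvent disfavouring O-alkylation.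

**Compound list**

1 | hexane-2,5-diol (one enantiomer, not meso; diol-derived stereocentres left unspecified in the SMILES of 1–4, 6, 11 and 13) | CC(O)CCC(C)O | starting material
2 | hexane-2,5-diyl dimethanesulfonate | CC(OS(C)(=O)=O)CCC(C)OS(C)(=O)=O | intermediate
3 | sodium 5-[(methylsulfonyl)oxy]hexane-2-thiolate (one centre inverted) | CC([S-])CCC(C)OS(C)(=O)=O.[Na+] | intermediate (not isolated)
4 | trans-2,5-dimethylthiolane | CC1CCC(C)S1 | intermediate
5 | methyl bromoacetate | COC(=O)CBr | starting material
6 | trans-1-(2-methoxy-2-oxoethyl)-2,5-dimethylthiolan-1-ium bromide | CC1CCC(C)[S+]1CC(=O)OC.[Br-] | intermediate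
7 | phlorisobutyrophenone, 1-(2,4,6-trihydroxyphenyl)-2-methylpropan-1-one | CC(C)C(=O)c1c(O)cc(O)cc1O | starting material
8 | 1-[2,6-dihydroxy-4-(methoxymethoxy)phenyl]-2-methylpropan-1-one | CC(C)C(=O)c1c(O)cc(OCOC)cc1O | intermediate
9 | 1-{3-[(dimethylamino)methyl]-2,6-dihydroxy-4-(methoxymethoxy)phenyl}-2-methylpropan-1-one | CC(C)C(=O)c1c(O)cc(OCOC)c(CN(C)C)c1O | intermediate
10 | [2,4-dihydroxy-6-(methoxymethoxy)-3-(2-methylpropanoyl)phenyl]-N,N,N-trimethylmethanaminium iodide | CC(C)C(=O)c1c(O)cc(OCOC)c(C[N+](C)(C)C)c1O.[I-] | intermediate
11 | trans-2,5-dimethylthiolanium (methoxycarbonyl)methylide | CC1CCC(C)[S+]1[CH-]C(=O)OC | intermediate (not isolated)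
12 | 3-hydroxy-5-(methoxymethoxy)-6-methylidene-2-(2-methylpropanoyl)cyclohexa-2,4-dien-1-one | C=C1C(=O)C(C(=O)C(C)C)=C(O)C=C1OCOC | intermediate (not isolated)
13 | 6-[(2R)-2-(trans-2,5-dimethylthiolan-1-ium-1-yl)-3-methoxy-3-oxopropyl]-3-hydroxy-5-(methoxymethoxy)-2-(2-methylpropanoyl)phenolate (productive epimer of the betaine) | CC1CCC(C)[S+]1[C@@H](C(=O)OC)Cc1c([O-])c(C(=O)C(C)C)c(O)cc1OCOC | intermediate (not isolated)
14 | methyl (2S)-6-hydroxy-4-(methoxymethoxy)-7-(2-methylpropanoyl)-2,3-dihydro-1-benzofuran-2-carboxylate | CC(C)C(=O)c1c(O)cc(OCOC)c2c1O[C@H](C(=O)OC)C2 | intermediate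
15 | 1-[(2S)-2-acetyl-6-hydroxy-4-(methoxymethoxy)-2,3-dihydro-1-benzofuran-7-yl]-2-methylpropan-1-one | CC(C)C(=O)c1c(O)cc(OCOC)c2c1O[C@H](C(C)=O)C2 | intermediate (not isolated)
16 | 1-[(2S)-6-hydroxy-2-(2-hydroxypropan-2-yl)-4-(methoxymethoxy)-2,3-dihydro-1-benzofuran-7-yl]-2-methylpropan-1-one | CC(C)C(=O)c1c(O)cc(OCOC)c2c1O[C@H](C(C)(C)O)C2 | intermediate
17 | 1-[(2S)-4,6-dihydroxy-2-(2-hydroxypropan-2-yl)-2,3-dihydro-1-benzofuran-7-yl]-2-methylpropan-1-one | CC(C)C(=O)c1c(O)cc(O)c2c1O[C@H](C(C)(C)O)C2 | intermediate
18 | prenyl bromide, 1-bromo-3-methylbut-2-ene | CC(C)=CCBr | starting material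
19 | 1-[(2S)-4,6-dihydroxy-2-(2-hydroxypropan-2-yl)-5-(3-methylbut-2-en-1-yl)-2,3-dihydro-1-benzofuran-7-yl]-2-methylpropan-1-one | CC(C)C(=O)c1c(O)c(CC=C(C)C)c(O)c2c1O[C@H](C(C)(C)O)C2 | intermediate (not isolated)
20 | garcinielliptone HD, (2S,7Z)-7-(1-hydroxy-2-methylpropylidene)-2-(2-hydroxypropan-2-yl)-5,5-bis(3-methylbut-2-en-1-yl)-2,3-dihydro-1-benzofuran-4,6(5H,7H)-dione | CC(C)=CCC1(CC=C(C)C)C(=O)C2=C(O[C@H](C(C)(C)O)C2)/C(=C(/O)C(C)C)C1=O | target

**Step count**

Total steps: 10. Longest linear sequence: 7 steps (steps 4 to 10 from phlorisobutyrophenone; the sulfonium branch, steps 1 to 3, joins at step 7).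

**Steps most likely to fail**

1. Step 7. Two processes threaten it: weak discrimination between the betaine epimers during ring closure (low enantiomeric purity at C2), and self-condensation of the quinone methide with the free ring position of its own phenolic precursor (methylene-bridged dimers).
   The fallback uses known chemistry only, sets out from 8 and rejoins the route at 16. Compound 8 is C-prenylated with prenyl bromide 18 (aq KOH, 0 °C) at one of its two equivalent ring positions to give the ortho-prenyl phenol F1. Both phenols are acetylated (Ac2O, pyridine, DMAP) to give the diacetate F2. Shi asymmetric epoxidation (D-fructose-derived ketone catalyst, KHSO5, K2CO3 buffer, MeCN/dimethoxymethane/H2O, 0 °C) should, by the spiro transition-state model, deliver the (R)-epoxide F3. K2CO3 in MeOH then removes the acetates to give the epoxy phenol F4, whose phenoxide ortho to the side chain opens the epoxide at its secondary carbon (5-exo-tet, inversion) to give 16. Step 8 is bypassed as well.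

2. Step 10. Competing O-prenylation, alkylation at the substituted carbons C3a or C7, and over-alkylation of the product enolate may divert material.
   The fallback sets out from 17 and arrives at 20 without a new isolated compound. It is a Tsuji–Trost prenylation with prenyl acetate, Pd(PPh3)4 (zerovalent palladium, 5 mol%) and K2CO3 in THF at rt. O-Prenyl ethers re-ionise under zerovalent palladium, so the reaction is funnelled to the C-allylated products, and the soft carbon nucleophile attacks the unsubstituted terminus of the π-prenyl complex. The sequence passes through 19 to 20.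

3. Step 8. The excess Grignard reagent may attack or enolise the aryl isopropyl ketone, and C2 may epimerise through enolate formation of the ester or of the intermediate methyl ketone.
   The fallback sets out from 14 and rejoins at 16 by three controlled additions at low temperature. MeNH(OMe)·HCl with iPrMgCl (THF, −20 °C) converts the ester into the Weinreb amide F5. MeMgBr at −78 °C (one equivalent beyond that consumed by the phenol) stops at the methyl ketone 15, which is now isolated. MeMgBr/CeCl3 (THF, −78 °C) then adds to this unhindered ketone to give 16.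

Further compounds
F1 | step 7 | 1-[2,6-dihydroxy-4-(methoxymethoxy)-3-(3-methylbut-2-en-1-yl)phenyl]-2-methylpropan-1-one | CC(C)C(=O)c1c(O)cc(OCOC)c(CC=C(C)C)c1O
F2 | step 7 | 5-(methoxymethoxy)-4-(3-methylbut-2-en-1-yl)-2-(2-methylpropanoyl)-1,3-phenylene diacetate | CC(C)C(=O)c1c(OC(C)=O)cc(OCOC)c(CC=C(C)C)c1OC(C)=O
F3 | step 7 | 4-{[(2R)-3,3-dimethyloxiran-2-yl]methyl}-5-(methoxymethoxy)-2-(2-methylpropanoyl)-1,3-phenylene diacetate | CC(C)C(=O)c1c(OC(C)=O)cc(OCOC)c(C[C@H]2OC2(C)C)c1OC(C)=O
F4 | step 7 | 1-[3-{[(2R)-3,3-dimethyloxiran-2-yl]methyl}-2,6-dihydroxy-4-(methoxymethoxy)phenyl]-2-methylpropan-1-one | CC(C)C(=O)c1c(O)cc(OCOC)c(C[C@H]2OC2(C)C)c1O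
F5 | step 8 | (2S)-6-hydroxy-N-methoxy-4-(methoxymethoxy)-N-methyl-7-(2-methylpropanoyl)-2,3-dihydro-1-benzofuran-2-carboxamide | CC(C)C(=O)c1c(O)cc(OCOC)c2c1O[C@H](C(=O)N(C)OC)C2
F0 | step 10 | none | none
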